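**Strategy**

The three contiguous bromines on the benzo ring are traced back to one amino group at C5 of an N1-Boc-protected 2,3-bis(methylsulfanyl)indole. C5 has C4 and C6 as its only ortho neighbours, and its para partner is the fully substituted ring-fusion carbon C7a, so the amine can steer electrophilic bromine only to C4 and C6. A single NBS operation therefore makes both outer C–Br bonds, and Sandmeyer exchange of the same nitrogen then supplies the C5 bromine. The precursor is built from 4-nitroaniline by Gassman oxindole synthesis, thionation, S-methylation, N-protection and nitro reduction. The carbamate tempers the para-diamine character of the ring, and all halogen is introduced after the heterocycle is complete.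

Key step: step 6

Remark: compounds 5, 6 and 7 (and F7, F8, F9, F12) carry one C–H stereocentre that is formed racemic and disappears on aromatization, so their SMILES are written without configuration. The target has no stereocentre.

**Route**

Step 1
Reactants: 1 4-nitroaniline; 2 ethyl 2-(methylsulfanyl)acetate
Product: 6 racemic 3-(methylsulfanyl)-5-nitroindolin-2-one, via N-chloro-4-nitroaniline 3 (not isolated), via azasulfonium chloride 4 (not isolated), via rearranged amino ester 5 (not isolated)
Conditions: t-BuOCl, CH2Cl2/MeCN, −65 °C; then 2; then Et3N, −65 °C → rt; then 2 M aq HCl, THF, 50 °C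
Reagents that add atoms: none
Why: Gassman oxindole synthesis: N-chlorination of the aniline, displacement of chloride at nitrogen by the sulfide, Et3N-induced ylide formation and [2,3]-sigmatropic (Sommelet–Hauser) rearrangement onto one of the two equivalent ortho carbons, then acid-catalysed lactamization, a sequence that suits electron-poor anilines because their N-chloro derivatives are stable; the C3 centre is formed racemic and is removed later by aromatization.

Step 2
Reactants: 6 racemic 3-(methylsulfanyl)-5-nitroindolin-2-one
Product: 7 racemic 3-(methylsulfanyl)-5-nitroindoline-2-thione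
Conditions: Lawesson's reagent (0.6 equiv), toluene, 80 °C, N2
Reagents that add atoms: Lawesson's reagent [2,4-bis(4-methoxyphenyl)-1,3,2,4-dithiadiphosphetane 2,4-disulfide], COc1ccc(cc1)P1(=S)SP(=S)(S1)c1ccc(OC)cc1
Why: Lactam-to-thiolactam O/S exchange with Lawesson's reagent (thionation through a four-membered thiaoxaphosphetane, Wittig-like) is standard for oxindoles and should tolerate the nitro group and the alkyl thioether; the crude thione is passed on quickly under N2 to avoid disulfide formation.

Step 3
Reactants: 7 racemic 3-(methylsulfanyl)-5-nitroindoline-2-thione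
Product: 8 2,3-bis(methylsulfanyl)-5-nitro-1H-indole
Conditions: MeI (1.05 equiv), K2CO3 (1.1 equiv), acetone, 0 °C → rt, N2
Reagents that add atoms: iodomethane, CI
Why: SN2 S-methylation of the thioamide (thiolate) at its soft sulfur gives the 2-methylsulfanyl-3H-indole, which tautomerizes to the aromatic 1H-indole and thereby erases the C3 stereocentre; the weak base and near-stoichiometric MeI should spare the indole nitrogen.

Step 4
Reactants: 8 2,3-bis(methylsulfanyl)-5-nitro-1H-indole; 9 di-tert-butyl dicarbonate
Product: 10 tert-butyl 2,3-bis(methylsulfanyl)-5-nitro-1H-indole-1-carboxylate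
Conditions: Boc2O (1.3 equiv), DMAP (0.1 equiv), MeCN, rt
Reagents that add atoms: di-tert-butyl dicarbonate (compound 9), CC(C)(C)OC(=O)OC(=O)OC(C)(C)C
Why: DMAP-catalysed N-acylation (carbamate formation) of the acidic nitroindole N–H with Boc2O is routine, and the carbamate is needed to lower the electron density of the pyrrole half before the amine is unveiled.

Step 5
Reactants: 10 tert-butyl 2,3-bis(methylsulfanyl)-5-nitro-1H-indole-1-carboxylate
Product: 11 tert-butyl 5-amino-2,3-bis(methylsulfanyl)-1H-indole-1-carboxylate
Conditions: Fe powder, NH4Cl, EtOH/H2O, 65 °C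
Reagents that add atoms: none
Why: Béchamp-type iron reduction of the aryl nitro group under near-neutral conditions avoids sulfur-poisoned hydrogenation catalysts and should leave the carbamate and both thioethers untouched.

Step 6
Reactants: 11 tert-butyl 5-amino-2,3-bis(methylsulfanyl)-1H-indole-1-carboxylate; 12 N-bromosuccinimide
Product: 15 tert-butyl 5-amino-4,6-dibromo-2,3-bis(methylsulfanyl)-1H-indole-1-carboxylate, via 4-bromo-5-aminoindole 13 (not isolated), via 6-bromo-5-aminoindole 14 (not isolated)
Conditions: NBS (2.05 equiv), anhydrous DMF, −40 → 0 °C, dark; aq Na2S2O3 quench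
Reagents that add atoms: N-bromosuccinimide (compound 12), O=C1CCC(=O)N1Br
Why: Each C–Br bond forms by electrophilic aromatic substitution: NBS delivers electrophilic bromine ortho to the free NH2, the arenium ion is stabilised by the nitrogen lone pair, and proton loss gives the bromoaniline and succinimide. The closest known reaction type is the NBS ortho,ortho-dibromination of para-substituted anilines in DMF. No ring is closed and no stereocentre is created. Regioselectivity is needed between C4/C6 and C7: the C5 amino group activates only its two ortho carbons because its para carbon is the quaternary C7a, C7 is meta to it, and C2 and C3 are blocked by sulfur; the first bromine may enter at either ortho carbon (13 or 14) and both monobromides converge on 15. Chemoselectivity is needed over the two thioethers and over oxidation of the para-diamine-like ring: the N1 carbamate lowers the electron density of the pyrrole half, anhydrous DMF at low temperature keeps any S-bromosulfonium from hydrolysing so that it passes its bromine on to the aniline ring, and NBS is held close to two equivalents.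

Step 7
Reactants: 15 tert-butyl 5-amino-4,6-dibromo-2,3-bis(methylsulfanyl)-1H-indole-1-carboxylate
Product: 17 tert-butyl 4,5,6-tribromo-2,3-bis(methylsulfanyl)-1H-indole-1-carboxylate, via arenediazonium bromide 16 (not isolated)
Conditions: t-BuONO (1.5 equiv), CuBr2 (1.2 equiv), MeCN, 0 → 60 °C
Reagents that add atoms: CuBr2, [Cu+2].[Br-].[Br-]
Why: Sandmeyer bromodediazoniation under anhydrous Doyle conditions: t-BuONO diazotizes the hindered 2,6-dibromoaniline in situ and the CuBr/CuBr2 couple converts the diazonium ion through an aryl radical into the aryl bromide, the standard way to a 1,2,3-tribromoarene; MeCN offers no easily abstracted hydrogen and the absence of aqueous acid protects the carbamate.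

Step 8
Reactants: 17 tert-butyl 4,5,6-tribromo-2,3-bis(methylsulfanyl)-1H-indole-1-carboxylate
Product: 18 4,5,6-tribromo-2,3-bis(methylsulfanyl)-1H-indole
Conditions: K2CO3 (0.3 equiv), MeOH/THF, rt → 40 °C
Reagents that add atoms: none
Why: Base-mediated methanolysis of the indole N-carbamate (acyl transfer to methoxide with the stabilised tribromoindolide as leaving group) is a known mild deprotection that avoids the acid-induced sulfenyl migration of 3-sulfanylindoles and tert-butyl cation capture by sulfur, and the unactivated aryl bromides do not undergo substitution.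

**Compound list**

1 | 4-nitroaniline | Nc1ccc(cc1)[N+](=O)[O-] | starting material
2 | ethyl 2-(methylsulfanyl)acetate | CCOC(=O)CSC | starting material
3 | N-chloro-4-nitroaniline | ClNc1ccc(cc1)[N+](=O)[O-] | intermediate
4 | (2-ethoxy-2-oxoethyl)(methyl)[(4-nitrophenyl)amino]sulfonium chloride (azasulfonium chloride) | CCOC(=O)C[S+](C)Nc1ccc(cc1)[N+](=O)[O-].[Cl-] | intermediate
5 | racemic ethyl 2-(2-amino-5-nitrophenyl)-2-(methylsulfanyl)acetate | CCOC(=O)C(SC)c1cc(ccc1N)[N+](=O)[O-] | intermediate
6 | racemic 3-(methylsulfanyl)-5-nitroindolin-2-one | CSC1C(=O)Nc2ccc(cc21)[N+](=O)[O-] | intermediate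
7 | racemic 3-(methylsulfanyl)-5-nitroindoline-2-thione | CSC1C(=S)Nc2ccc(cc21)[N+](=O)[O-] | intermediate
8 | 2,3-bis(methylsulfanyl)-5-nitro-1H-indole | CSc1[nH]c2ccc(cc2c1SC)[N+](=O)[O-] | intermediate
9 | di-tert-butyl dicarbonate | CC(C)(C)OC(=O)OC(=O)OC(C)(C)C | starting material
10 | tert-butyl 2,3-bis(methylsulfanyl)-5-nitro-1H-indole-1-carboxylate | CSc1c(SC)c2cc(ccc2n1C(=O)OC(C)(C)C)[N+](=O)[O-] | intermediate
11 | tert-butyl 5-amino-2,3-bis(methylsulfanyl)-1H-indole-1-carboxylate | CSc1c(SC)c2cc(N)ccc2n1C(=O)OC(C)(C)C | intermediate
12 | N-bromosuccinimide | O=C1CCC(=O)N1Br | starting material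
13 | tert-butyl 5-amino-4-bromo-2,3-bis(methylsulfanyl)-1H-indole-1-carboxylate | CSc1c(SC)c2c(Br)c(N)ccc2n1C(=O)OC(C)(C)C | intermediate
14 | tert-butyl 5-amino-6-bromo-2,3-bis(methylsulfanyl)-1H-indole-1-carboxylate | CSc1c(SC)c2cc(N)c(Br)cc2n1C(=O)OC(C)(C)C | intermediate
15 | tert-butyl 5-amino-4,6-dibromo-2,3-bis(methylsulfanyl)-1H-indole-1-carboxylate | CSc1c(SC)c2c(Br)c(N)c(Br)cc2n1C(=O)OC(C)(C)C | intermediate
16 | 4,6-dibromo-1-(tert-butoxycarbonyl)-2,3-bis(methylsulfanyl)-1H-indole-5-diazonium bromide | CSc1c(SC)c2c(Br)c([N+]#N)c(Br)cc2n1C(=O)OC(C)(C)C.[Br-] | intermediate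
17 | tert-butyl 4,5,6-tribromo-2,3-bis(methylsulfanyl)-1H-indole-1-carboxylate | CSc1c(SC)c2c(Br)c(Br)c(Br)cc2n1C(=O)OC(C)(C)C | intermediate
18 | 4,5,6-tribromo-2,3-bis(methylsulfanyl)-1H-indole | CSc1[nH]c2cc(Br)c(Br)c(Br)c2c1SC | target

**Step count**

Total step count: 8. Longest linear sequence: 8 steps (1 → 18).

**Steps most likely to fail and fallbacks**

Step 6 (double bromination). Bromine transfer to the thioether sulfur, ending in sulfoxide on work-up, or one-electron oxidation of the electron-rich aminoindole may outpace ring bromination. The second substitution at the hindered C4 next to the C3 sulfur may also stall. The fallback moves the same amine-directed dibromination and Sandmeyer exchange to the benzene stage, where no sulfur is present, and builds the heterocycle afterwards. It sets out from 1 (and later uses 2) and comes back to the route at 18. Bromination of 1 with Br2 in AcOH should give 2,6-dibromo-4-nitroaniline F1. Treatment with t-BuONO and CuBr2 in MeCN should convert it, by way of 2,6-dibromo-4-nitrobenzenediazonium bromide F2, into 1,2,3-tribromo-5-nitrobenzene F3. Fe/NH4Cl reduction should then give 3,4,5-tribromoaniline F4, whose two ortho positions are equivalent. Gassman oxindole synthesis with 2 (t-BuOCl; 2; Et3N; aq HCl) should run through N-chloro-3,4,5-tribromoaniline F5, the azasulfonium chloride (2-ethoxy-2-oxoethyl)(methyl)[(3,4,5-tribromophenyl)amino]sulfonium chloride F6 and ethyl 2-(6-amino-2,3,4-tribromophenyl)-2-(methylsulfanyl)acetate F7 to 4,5,6-tribromo-3-(methylsulfanyl)indolin-2-one F8. Lawesson's reagent should give 4,5,6-tribromo-3-(methylsulfanyl)indoline-2-thione F9, and MeI/K2CO3 should then deliver 18.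

Step 7 (Sandmeyer exchange). Diazotization of the hindered, weakly basic amine may be slow, and hydrodediazoniation or attack of the nitrite/CuBr2 couple on sulfur may compete. The fallback separates diazotization from bromide delivery. It sets out from 15 and comes back at 17. NOBF4 in MeCN at −30 °C should give the isolable salt 4,6-dibromo-1-(tert-butoxycarbonyl)-2,3-bis(methylsulfanyl)-1H-indole-5-diazonium tetrafluoroborate F10, precipitated with Et2O. This salt is then treated with KBr and catalytic CuBr, CuBr2 and 1,10-phenanthroline in MeCN at rt (catalytic Sandmeyer bromination of an isolated diazonium salt) to give 17.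

Step 2 (thionation). The C3 sulfur substituent may be lost under the thionation conditions, or the thione may be oxidised by air to a disulfide before it can be alkylated. The fallback avoids the oxindole and the thione altogether and makes the C2–S bond by electrophilic sulfenylation. It sets out from 1 (through its N-chloro derivative 3) and comes back at 8. Compound 3 is combined with commercial 1,1-dimethoxy-2-(methylsulfanyl)ethane (COC(OC)CSC) in a Gassman indole synthesis to give (2,2-dimethoxyethyl)(methyl)[(4-nitrophenyl)amino]sulfonium chloride F11. Et3N should induce rearrangement to racemic 2-[2,2-dimethoxy-1-(methylsulfanyl)ethyl]-4-nitroaniline F12, and aqueous HCl should cyclize this to 3-(methylsulfanyl)-5-nitro-1H-indole F13. A second sulfenylation with methanesulfenyl chloride F14 (made in the flask from dimethyl disulfide and SO2Cl2, CH2Cl2, 0 °C → rt) should proceed by ipso attack at C3 and 1,2-shift of sulfur to C2, giving 8.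

**Further compounds**

F1 | step 6 | 2,6-dibromo-4-nitroaniline | Nc1c(Br)cc(cc1Br)[N+](=O)[O-]
F2 | step 6 | 2,6-dibromo-4-nitrobenzenediazonium bromide | [O-][N+](=O)c1cc(Br)c([N+]#N)c(Br)c1.[Br-]
F3 | step 6 | 1,2,3-tribromo-5-nitrobenzene | [O-][N+](=O)c1cc(Br)c(Br)c(Br)c1
F4 | step 6 | 3,4,5-tribromoaniline | Nc1cc(Br)c(Br)c(Br)c1
F5 | step 6 | N-chloro-3,4,5-tribromoaniline | ClNc1cc(Br)c(Br)c(Br)c1
F6 | step 6 | (2-ethoxy-2-oxoethyl)(methyl)[(3,4,5-tribromophenyl)amino]sulfonium chloride | CCOC(=O)C[S+](C)Nc1cc(Br)c(Br)c(Br)c1.[Cl-]
F7 | step 6 | racemic ethyl 2-(6-amino-2,3,4-tribromophenyl)-2-(methylsulfanyl)acetate | CCOC(=O)C(SC)c1c(N)cc(Br)c(Br)c1Br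
F8 | step 6 | racemic 4,5,6-tribromo-3-(methylsulfanyl)indolin-2-one | CSC1C(=O)Nc2cc(Br)c(Br)c(Br)c21
F9 | step 6 | racemic 4,5,6-tribromo-3-(methylsulfanyl)indoline-2-thione | CSC1C(=S)Nc2cc(Br)c(Br)c(Br)c21
F10 | step 7 | 4,6-dibromo-1-(tert-butoxycarbonyl)-2,3-bis(methylsulfanyl)-1H-indole-5-diazonium tetrafluoroborate | CSc1c(SC)c2c(Br)c([N+]#N)c(Br)cc2n1C(=O)OC(C)(C)C.F[B-](F)(F)F
F11 | step 2 | (2,2-dimethoxyethyl)(methyl)[(4-nitrophenyl)amino]sulfonium chloride | COC(OC)C[S+](C)Nc1ccc(cc1)[N+](=O)[O-].[Cl-]
F12 | step 2 | racemic 2-[2,2-dimethoxy-1-(methylsulfanyl)ethyl]-4-nitroaniline | COC(OC)C(SC)c1cc(ccc1N)[N+](=O)[O-]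
F13 | step 2 | 3-(methylsulfanyl)-5-nitro-1H-indole | CSc1c[nH]c2ccc(cc12)[N+](=O)[O-]
F14 | step 2 | methanesulfenyl chloride | CSCl
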